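## Analysis of the target

The target is a tetracyclic meroterpenoid. A cyclobutane (ring A: C1, C9, C10, C11) is trans-fused to a nine-membered carbocycle (ring B: C1–C9). Ring B is trans-fused at C4–C5 to a dihydropyran (ring C: O, C4, C5, C1', C2', C3'), which is annulated to an enolised 2-isobutyryl-4,4-dimethylcyclohexane-1,3,5-trione (ring D: C2'–C7'). The four stereocentres are (1R,4S,5R,9S). C1/C9 form the trans cyclobutane junction and C4/C5 the trans B/C junction, with the C4 methyl and the C5 hydrogen on opposite faces; C4 is a fully substituted tertiary ether carbon. The two pairs are insulated from each other by C2–C3 on one side and C6–C8 on the other, so neither can be trusted to control the other across a flexible medium ring. Sensitive groups are the exocyclic C8 methylidene (acid isomerisation, and transannular cyclisation if a cation forms at C4), the ionisable tertiary C4–O bond, the acidic chelating β-triketone and the strained cyclobutane. The synthesis is hard for three reasons: a nine-membered ring must be closed next to a trans-fused four-membered ring, two remote stereo-pairs must be set in the right absolute sense, and the unsymmetrical trione must be joined through the right oxygen. The strategy rests on C2–C3, the only ring-B bond that is a plain CH2–CH2 link between two carbons (C1 and C4) that can each carry a vinyl group without touching a stereocentre. Ring B can therefore be closed there by olefin metathesis after all four stereocentres are already in place.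

## Retrosynthetic reasoning

Ring C is opened at the enol ether bond O–C3', which leads from 33 to the hydroxy trione 32. The C4–O bond is left intact, so C4 can be installed early as a tertiary alcohol of fixed configuration. The forward step is a cyclodehydration of the C4 hydroxyl onto the C3' carbonyl.

The C1'–C2' bond is cut next, giving aldehyde 28 and the trione 30. This brings the whole of ring D in as one piece; the forward reaction is a reductive Knoevenagel alkylation. 30 comes from 29 by double C-methylation at one ring carbon.

Functional-group changes lead from 28 back to 24. The aldehyde comes from the primary alcohol of diol 27, the diol from acetonide 26, the C8 methylidene from ketone 25, and the saturated C2–C3 unit from alkene 24. C8 stays a ketone through ring closure and hydrogenation so that the metathesis alkene is the only C=C present when hydrogen is added. The methylidene is introduced before any acid is used on the free diol.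

Ring B is cut at C2=C3, giving the divinyl ketone 23. No other ring-B bond can be broken without involving a stereocentre or a heteroatom-bearing carbon. The forward reaction must join a cyclobutyl vinyl group to a vinyl group on the quaternary C4 with loss of the two terminal CH2 groups, and it creates no stereocentre.

23 is cut at C7–C8 into alkyl iodide 21 (as its organolithium 22) and Weinreb amide 10. This divides the molecule into two halves that each carry one stereo-pair, so each pair can be made enantiopure on its own. The forward reaction is an acyl substitution that stops at the ketone.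

Fragment 1 (10) goes back through ester 9 and aldehyde 8 to the pseudo-acid 6, to the bicyclic enone 4 and its silyloxy precursor 3, and so to 1 and 2. The cyclobutane is made by enone–alkene photocycloaddition, with the head-to-tail orientation placing CMe2 next to the future C1. The five-membered ring is then cut so that its carbonyl carbon becomes C8 and the former C4 becomes the vinyl CH (C2). The silyloxy group of 1 does two jobs: it directs the alkene to one face, which fixes C9, and it leaves by elimination to give the enone needed for the cut; an unsubstituted enone would give racemic material. C1 is then inverted through the aldehyde enol to the more stable trans arrangement.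

Fragment 2 (21) goes back through alcohol 20 to the divinyl acetonide 18, diol 17, lactol 16, diol acetal 15, epoxy alcohol 14, allylic alcohol 13, enoate 12 and ketone 11. C4 and C5 are set together by asymmetric epoxidation of the E-allylic alcohol and anti opening at C5 by a vinyl copper nucleophile. The C4 vinyl group cannot be present during that opening, because an alkenyl epoxide would react at the alkene terminus, so it is carried as a dimethyl acetal and unmasked afterwards by a phosphorus ylide. The C5 vinyl group becomes the C6–C7 chain by anti-Markovnikov hydration.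

## Alternatives that were turned down

Alternative 1: Ring C would be made last by cutting C1'–C2' and O–C4 together. The ring-B enal A2 would condense with 30 at C1', and the resulting 1-oxatriene would close by 6π electrocyclisation to the 2H-pyran A1.
- For it: one step forms two bonds, ring C and the quaternary C4. On step economy for ring C it is stronger than the chosen route, which needs an acetonide, an oxidation, a reductive coupling and a dehydration.
- Against it: C4 would be set by the direction of a reversible electrocyclisation on a flexible nine-membered ring. 2H-pyrans equilibrate with their open dienones, so C4 would be under thermodynamic control with no element that guarantees the 4S configuration relative to C1/C9. The C5=C1' bond of A1 would then have to be reduced from one face, in the presence of the enolised trione, to set C5. The tetrasubstituted enal A2 also needs ring B to be built first, which this plan does not address.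
- Comparison: the chosen route is longer at the end, but C4 and C5 are fixed by a stereospecific epoxidation–opening pair before any ring is closed.

Alternative 2: Ring A would be made late by cutting C9–C10 and C1–C11. The Z-cyclononenone acetonide A4 would be irradiated with 2, and the adduct equilibrated with base to the trans-fused ketone A3, which is the same compound as 25.
- For it: it avoids a separate cyclobutane fragment and the fragment coupling, and it converges on an intermediate of the chosen route. The base equilibration to the trans junction is as reliable as in the chosen route. On step count for ring A it is stronger.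
- Against it: the absolute configuration at C1/C9 would have to be induced by the C4/C5 pair across the nine-membered ring, and there is no structural reason for one enone face to be preferred. Medium-ring enones also isomerise Z to E on excitation, and the head-to-head orientation competes. A4 itself still needs a nine-membered ring closure.
- Comparison: the chosen route sets C9 by a substituent directly on the five-membered enone and relays nothing across ring B.

Alternative 3: Ring B would be closed at C4–C5. The bromo ester A6 would be reduced by a divalent samarium reagent to a trivalent samarium enolate, whose C5 adds to the C4 methyl ketone to give the β-hydroxy ester A5.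
- For it: the ring and both C4 and C5 form in one step, and the ester of A5 is one reduction away from 27. It avoids a metathesis at a hindered vinyl group. On step economy and on the ease of making the open-chain precursor it is stronger.
- Against it: two new stereocentres would be created in the ring-closing event, remote from C1/C9. Four diastereomers are possible, and the outcome depends on a chelated nine-membered transition state in which the ketone's two substituents (methyl and a CH2 chain) differ little. Ketyl formation at the ketone and simple reduction of the bromide compete.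
- Comparison: the chosen ring closure creates no stereocentre, so its only risk is whether the ring forms.

Key step: step 17

Assumption: atoms carry caryophyllane numbers (C1'–C7' for the aldehyde-derived carbon and ring D); enolised triones are drawn as the single tautomer of the target SMILES, and lactol 16 as its oxolane form (anomer mixture).

## Route

Step 1
Reactants: 1 (4R)-4-[(tert-butyldimethylsilyl)oxy]cyclopent-2-en-1-one; 2 isobutylene (2-methylpropene)
Product: 3 (1S,4R,5S)-4-[(tert-butyldimethylsilyl)oxy]-6,6-dimethylbicyclo[3.2.0]heptan-2-one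
Conditions: 2 (excess, condensed), CH2Cl2, hν (Pyrex filter, about 350 nm), −78 °C
Reagents that add atoms: none
Why: Enone–alkene [2+2] photocycloaddition; the head-to-tail orientation (CMe2 bonded to the enone β-carbon) is expected for an electron-rich 1,1-disubstituted alkene, and the alkene should add anti to the silyloxy group, which sets the future C9 and C1 (cis, as a bicyclo[3.2.0] system must be). The head-to-head isomer and any syn adduct are removed by chromatography before step 2, because the syn adduct would lead to the enantiomer of 4.

Step 2
Reactants: 3 (1S,4R,5S)-4-[(tert-butyldimethylsilyl)oxy]-6,6-dimethylbicyclo[3.2.0]heptan-2-one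
Product: 4 (1S,5S)-6,6-dimethylbicyclo[3.2.0]hept-3-en-2-one
Conditions: DBU, CH2Cl2, 0 °C → rt
Reagents that add atoms: none
Why: E1cB elimination of the β-silyloxy ketone; the directing stereocentre is erased and the two ring-fusion centres, which cannot epimerise singly in this cis-locked bicycle, are untouched.

Step 3
Reactants: 4 (1S,5S)-6,6-dimethylbicyclo[3.2.0]hept-3-en-2-one
Product: 6 (1S,5S)-4-hydroxy-6,6-dimethyl-3-oxabicyclo[3.2.0]heptan-2-one (cis pseudo-acid, anomer mixture), via keto-dialdehyde 5 (not isolated)
Conditions: O3, CH2Cl2/MeOH, −78 °C; Me2S, −78 °C → rt; then NaIO4, THF/H2O, rt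
Reagents that add atoms: ozone, O=[O+][O-]; water, O
Why: Ozonolysis of the conjugated C3=C4 bond, then periodate cleavage of the resulting 1,2-dicarbonyl, removes C3 as formic acid. The acid on the future C9 and the aldehyde on the future C1 close to the cis hydroxy-lactone, which keeps the aldehyde α-centre from epimerising at this stage.

Step 4
Reactants: 6 (1S,5S)-4-hydroxy-6,6-dimethyl-3-oxabicyclo[3.2.0]heptan-2-one
Product: 8 methyl (1S,2R)-2-formyl-3,3-dimethylcyclobutane-1-carboxylate (trans), via cis-formyl ester 7 (not isolated)
Conditions: MeI, KHCO3, DMF, rt; remove MeI; then DBU (0.2 equiv), CH2Cl2, rt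
Reagents that add atoms: iodomethane, CI
Why: Carboxylate alkylation of the ring-opened pseudo-acid gives the normal methyl ester; catalytic base then equilibrates only the much more acidic aldehyde α-centre (C1) to the more stable trans-1,2-disubstituted cyclobutane, so C9 keeps the configuration set in step 1. Residual cis isomer is removed by chromatography so that it cannot erode enantiopurity later.

Step 5
Reactants: 8 methyl (1S,2R)-2-formyl-3,3-dimethylcyclobutane-1-carboxylate
Product: 9 methyl (1S,2R)-2-ethenyl-3,3-dimethylcyclobutane-1-carboxylate
Conditions: Ph3PCH3Br, KOt-Bu, THF, 0 °C; then 8, −78 → 0 °C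
Reagents that add atoms: methyltriphenylphosphonium bromide, C[P+](c1ccccc1)(c1ccccc1)c1ccccc1.[Br-]
Why: Wittig methylenation; the ylide reacts with the aldehyde far faster than with the ester, and the α-centre is already in its thermodynamic trans arrangement.

Step 6
Reactants: 9 methyl (1S,2R)-2-ethenyl-3,3-dimethylcyclobutane-1-carboxylate
Product: 10 (1S,2R)-2-ethenyl-N-methoxy-N,3,3-trimethylcyclobutane-1-carboxamide
Conditions: MeNH(OMe)·HCl, i-PrMgCl, THF, −20 → 0 °C
Reagents that add atoms: N,O-dimethylhydroxylamine hydrochloride, CNOC.Cl
Why: Direct aminolysis of the ester by the magnesium amide of N,O-dimethylhydroxylamine (Weinreb amide formation); the trans arrangement is the stable one, so the basic medium does not threaten C9.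

Step 7
Reactants: 11 1,1-dimethoxypropan-2-one
Product: 12 ethyl (2E)-4,4-dimethoxy-3-methylbut-2-enoate
Conditions: (EtO)2P(O)CH2CO2Et, NaH, THF, 0 °C → rt
Reagents that add atoms: triethyl phosphonoacetate, CCOC(=O)CP(=O)(OCC)OCC
Why: Horner–Wadsworth–Emmons olefination of a methyl ketone; the ester should end up trans to the larger dimethoxymethyl group, and any Z isomer is separated.

Step 8
Reactants: 12 ethyl (2E)-4,4-dimethoxy-3-methylbut-2-enoate
Product: 13 (2E)-4,4-dimethoxy-3-methylbut-2-en-1-ol
Conditions: i-Bu2AlH, CH2Cl2, −78 → 0 °C; potassium sodium tartrate work-up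
Reagents that add atoms: none
Why: 1,2-Reduction of the conjugated ester to the allylic alcohol; the acetal is inert to the hydride.

Step 9
Reactants: 13 (2E)-4,4-dimethoxy-3-methylbut-2-en-1-ol
Product: 14 [(2S,3R)-3-(dimethoxymethyl)-3-methyloxiran-2-yl]methanol
Conditions: Ti(OiPr)4 (10 mol%), L-(+)-diethyl tartrate (12 mol%), t-BuOOH, 4 Å molecular sieves, CH2Cl2, −20 °C
Reagents that add atoms: tert-butyl hydroperoxide, CC(C)(C)OO
Why: Sharpless asymmetric epoxidation of an E-trisubstituted allylic alcohol; the L-(+)-tartrate catalyst delivers oxygen to the face that makes the hydroxymethyl-bearing carbon S, which fixes the absolute configuration of C4 (the future tertiary ether carbon) by reagent control.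

Step 10
Reactants: 14 [(2S,3R)-3-(dimethoxymethyl)-3-methyloxiran-2-yl]methanol
Product: 15 (2R,3R)-2-ethenyl-4,4-dimethoxy-3-methylbutane-1,3-diol
Conditions: CH2=CHMgBr (3 equiv), CuI (15 mol%), THF/Et2O, −30 → 0 °C
Reagents that add atoms: vinylmagnesium bromide, C=C[Mg]Br
Why: Copper-catalysed SN2 opening of the 2,3-epoxy alcohol at its less substituted carbon (the other epoxide carbon is quaternary), with inversion; this sets C5 relative to C4 stereospecifically and gives the 1,3-diol. No alkenyl group is on the epoxide, so SN2' opening cannot compete.

Step 11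
Reactants: 15 (2R,3R)-2-ethenyl-4,4-dimethoxy-3-methylbutane-1,3-diol
Product: 16 (3R,4R)-4-ethenyl-3-methyloxolane-2,3-diol (lactol)
Conditions: 2 M HCl, THF, 40 °C
Reagents that add atoms: water, O
Why: Acetal hydrolysis assisted by the primary hydroxyl, which captures the aldehyde as a five-membered hemiacetal; the tertiary alcohol is not yet allylic and tolerates the acid.

Step 12
Reactants: 16 (3R,4R)-4-ethenyl-3-methyloxolane-2,3-diol
Product: 17 (2R,3S)-2-ethenyl-3-methylpent-4-ene-1,3-diol
Conditions: Ph3PCH3Br (4 equiv), KOt-Bu (4 equiv), THF, 0 → 45 °C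
Reagents that add atoms: methyltriphenylphosphonium bromide, C[P+](c1ccccc1)(c1ccccc1)c1ccccc1.[Br-]
Why: Wittig methylenation of a lactol through its open hydroxy-aldehyde form; the aldehyde carbon is attached to the quaternary C4, so no centre can epimerise.

Step 13
Reactants: 17 (2R,3S)-2-ethenyl-3-methylpent-4-ene-1,3-diol
Product: 18 (4S,5R)-4,5-diethenyl-2,2,4-trimethyl-1,3-dioxane
Conditions: 2-methoxypropene, PPTS (cat.), CH2Cl2, 0 °C
Reagents that add atoms: 2-methoxypropene, C=C(C)OC
Why: Acetonide formation on the only diol present; the enol ether and a weak acid are used because the tertiary hydroxyl is now allylic and would ionise under stronger acid.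

Step 14
Reactants: 18 (4S,5R)-4,5-diethenyl-2,2,4-trimethyl-1,3-dioxane
Product: 20 2-[(4S,5R)-4-ethenyl-2,2,4-trimethyl-1,3-dioxan-5-yl]ethan-1-ol, via B-alkyl-9-BBN adduct 19 (not isolated)
Conditions: 9-BBN (1.1 equiv), THF, 0 °C → rt; then NaOH, H2O2, 0 °C
Reagents that add atoms: hydrogen peroxide, OO
Why: Anti-Markovnikov hydroboration–oxidation with a bulky dialkylborane; the C5 vinyl group should react first because the C4 vinyl group sits on a fully substituted carbon and is deactivated by the allylic oxygen.

Step 15
Reactants: 20 2-[(4S,5R)-4-ethenyl-2,2,4-trimethyl-1,3-dioxan-5-yl]ethan-1-ol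
Product: 21 (4S,5R)-4-ethenyl-5-(2-iodoethyl)-2,2,4-trimethyl-1,3-dioxane
Conditions: I2, PPh3, imidazole, CH2Cl2, 0 °C
Reagents that add atoms: iodine, II
Why: Appel-type iodination of a primary alcohol; imidazole buffers the medium so that the allylic acetal survives.

Step 16
Reactants: 21 (4S,5R)-4-ethenyl-5-(2-iodoethyl)-2,2,4-trimethyl-1,3-dioxane; 10 (1S,2R)-2-ethenyl-N-methoxy-N,3,3-trimethylcyclobutane-1-carboxamide
Product: 23 1-[(1S,2R)-2-ethenyl-3,3-dimethylcyclobutyl]-3-[(4S,5R)-4-ethenyl-2,2,4-trimethyl-1,3-dioxan-5-yl]propan-1-one, via alkyllithium 22 (not isolated)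
Conditions: t-BuLi (2.1 equiv), Et2O/pentane, −78 °C; then 10, −78 °C; NH4Cl (aq.) at −78 °C
Reagents that add atoms: none
Why: Iodine–lithium exchange, then acylation of the primary alkyllithium by the Weinreb amide, whose chelated tetrahedral adduct prevents over-addition. The mixture is kept at −78 °C because 22 is a 5-hexenyllithium that would cyclise onto the C4 vinyl group on warming.

Step 17
Reactants: 23 1-[(1S,2R)-2-ethenyl-3,3-dimethylcyclobutyl]-3-[(4S,5R)-4-ethenyl-2,2,4-trimethyl-1,3-dioxan-5-yl]propan-1-one
Product: 24 (1R,2Z,4S,5R,9S)-4-hydroxy-5-(hydroxymethyl)-4,11,11-trimethylbicyclo[7.2.0]undec-2-en-8-one, as the isopropylidene acetal of the C4 hydroxyl and the C5 hydroxymethyl group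
Conditions: second-generation Grubbs catalyst (H2IMes)(PCy3)Cl2Ru=CHPh (10 mol%, in portions), toluene (1 mM), 80 °C, argon sparge
Reagents that add atoms: none
Why: Ring-closing olefin metathesis: the ruthenium benzylidene first exchanges with the cyclobutyl vinyl group, the less hindered of the two, to give a C2 alkylidene; intramolecular [2+2] with the C4 vinyl group gives a ruthenacyclobutane whose cycloreversion forms C2=C3 and a ruthenium methylidene, and the two terminal CH2 groups leave as ethene, which is swept out so that closure is not reversed. The closest known reaction type is ring-closing metathesis to eight- and nine-membered carbocycles that carry ring fusions or other conformational constraints. Ring B is the only ring closed: a nine-membered carbocycle formed by joining the alkene carbons C2 and C3, both of which end up in the ring, with the Z geometry that a cyclononene accommodates. No stereocentre is formed; C1, C9, C4 and C5 are spectators, and the alkene geometry is erased in step 18. The selectivity needed is cyclisation over acyclic diene oligomerisation, which should be served by high dilution and portionwise catalyst, by the gauche placing of the C4 vinyl group and the C5 side chain on the dioxane (the trans relationship that ring C has in 33), by the trans cyclobutane and by the sp2 C8, which together remove most rotors of the tether. Site selectivity is not an issue because 23 has no other alkene, and the ketone and the acetal are inert to the catalyst. The slow partner is the vinyl group on the fully substituted, oxygen-bearing C4, which is why the catalyst is expected to load at the other terminus and the reaction is run hot.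

Step 18
Reactants: 24 Z-cyclononenone acetonide (as named in step 17)
Product: 25 (1R,4S,5R,9S)-4-hydroxy-5-(hydroxymethyl)-4,11,11-trimethylbicyclo[7.2.0]undecan-8-one, as the same isopropylidene acetal
Conditions: H2 (1 atm), Rh/Al2O3 (5 wt%), EtOAc, rt
Reagents that add atoms: none
Why: Heterogeneous hydrogenation of the only alkene; rhodium on alumina is chosen over palladium because the alkene is allylic to the C4–O bond, which palladium could hydrogenolyse.

Step 19
Reactants: 25 saturated ketone acetonide (as named in step 18)
Product: 26 (1R,4S,5R,9S)-4-hydroxy-5-(hydroxymethyl)-4,11,11-trimethyl-8-methylidenebicyclo[7.2.0]undecane, as the same isopropylidene acetal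
Conditions: Ph3PCH3Br, KOt-Bu, toluene, 80 °C
Reagents that add atoms: methyltriphenylphosphonium bromide, C[P+](c1ccccc1)(c1ccccc1)c1ccccc1.[Br-]
Why: Wittig methylenation of the hindered C8 ketone; C9 is epimerisable under these conditions, but the trans ring fusion already present is the more stable one.

Step 20
Reactants: 26 methylidene acetonide (as named in step 19)
Product: 27 (1R,4S,5R,9S)-5-(hydroxymethyl)-4,11,11-trimethyl-8-methylidenebicyclo[7.2.0]undecan-4-ol
Conditions: AcOH/THF/H2O (3:1:1), 40 °C
Reagents that add atoms: none
Why: Hydrolysis of the isopropylidene acetal; weak aqueous acid is used because the 1,1-disubstituted alkene and the tertiary C4–O bond do not tolerate strong acid.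

Step 21
Reactants: 27 (1R,4S,5R,9S)-5-(hydroxymethyl)-4,11,11-trimethyl-8-methylidenebicyclo[7.2.0]undecan-4-ol
Product: 28 (1R,4S,5S,9S)-4-hydroxy-4,11,11-trimethyl-8-methylidenebicyclo[7.2.0]undecane-5-carbaldehyde (same spatial arrangement at C5; the descriptor changes with the priorities)
Conditions: TEMPO (10 mol%), PhI(OAc)2, CH2Cl2, rt
Reagents that add atoms: none
Why: Oxoammonium oxidation, selective for the primary alcohol in the presence of the tertiary one; the medium is non-basic, so the α-centre C5 should not epimerise. The aldehyde is used at once.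

Step 22
Reactants: 29 phlorisobutyrophenone (1-(2,4,6-trihydroxyphenyl)-2-methylpropan-1-one)
Product: 30 3,5-dihydroxy-6,6-dimethyl-2-(2-methylpropanoyl)cyclohexa-2,4-dien-1-one (enol form of 2-isobutyryl-4,4-dimethylcyclohexane-1,3,5-trione)
Conditions: NaOMe (3 equiv), MeI (2.2 equiv), MeOH, 0 °C → rt
Reagents that add atoms: iodomethane, CI
Why: Dearomatising double C-methylation of an acylphloroglucinol at one ring carbon; the stoichiometry is held at two methyl groups and the product is separated from under- and over-methylated material.

Step 23
Reactants: 28 (1R,4S,5S,9S)-4-hydroxy-4,11,11-trimethyl-8-methylidenebicyclo[7.2.0]undecane-5-carbaldehyde; 30 3,5-dihydroxy-6,6-dimethyl-2-(2-methylpropanoyl)cyclohexa-2,4-dien-1-one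
Product: 32 3,5-dihydroxy-4-{[(1R,4S,5R,9S)-4-hydroxy-4,11,11-trimethyl-8-methylidenebicyclo[7.2.0]undecan-5-yl]methyl}-6,6-dimethyl-2-(2-methylpropanoyl)cyclohexa-2,4-dien-1-one, via Knoevenagel alkylidene 31 (not isolated)
Conditions: diethyl 2,6-dimethyl-1,4-dihydropyridine-3,5-dicarboxylate (Hantzsch ester, 1.2 equiv), L-proline (20 mol%), CH2Cl2, rt
Reagents that add atoms: none
Why: Three-component reductive alkylation: Knoevenagel condensation at the only free ring CH of the trione (C2'), then conjugate hydride transfer from the Hantzsch ester to the alkylidene, which should be faster than Michael addition of a second trione. C5 is not changed provided the aldehyde does not linger as its enamine.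

Step 24
Reactants: 32 hydroxy trione (as named in step 23)
Product: 33 CNP0497637.1, the (1R,4S,5R,9S) tetracycle in which the C4 oxygen is bonded to C3' of the enolised 2-isobutyryl-4,4-dimethyl trione ring
Conditions: PPTS (10 mol%), 4 Å molecular sieves, toluene, 50 °C
Reagents that add atoms: none
Why: Cyclodehydration of a 2-(3-hydroxyalkyl)-1,3-dione to a fused dihydropyran: the tertiary hydroxyl adds 6-exo-trig to the C3' carbonyl and water is lost to give the vinylogous ester, so the C4–O bond is never broken and C4 keeps its configuration. C3' rather than C7' should react because the C7' oxygen is held in the hydrogen-bonded acyl-enol chelate and is the less carbonyl-like of the two.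

## Compound list

1 | (4R)-4-[(tert-butyldimethylsilyl)oxy]cyclopent-2-en-1-one | O=C1C=C[C@H](O[Si](C)(C)C(C)(C)C)C1 | starting material
2 | isobutylene (2-methylpropene) | C=C(C)C | starting material
3 | (1S,4R,5S)-4-[(tert-butyldimethylsilyl)oxy]-6,6-dimethylbicyclo[3.2.0]heptan-2-one | O=C1C[C@@H](O[Si](C)(C)C(C)(C)C)[C@H]2[C@@H]1CC2(C)C | intermediate
4 | (1S,5S)-6,6-dimethylbicyclo[3.2.0]hept-3-en-2-one | O=C1C=C[C@H]2[C@@H]1CC2(C)C | intermediate
5 | 2-[(1S,2S)-2-formyl-3,3-dimethylcyclobutyl]-2-oxoacetaldehyde | O=C[C@H]1[C@H](CC1(C)C)C(=O)C=O | intermediate (not isolated)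
6 | (1S,5S)-4-hydroxy-6,6-dimethyl-3-oxabicyclo[3.2.0]heptan-2-one | O=C1OC(O)[C@H]2[C@@H]1CC2(C)C | intermediate
7 | methyl (1S,2S)-2-formyl-3,3-dimethylcyclobutane-1-carboxylate (cis) | O=C[C@H]1[C@H](CC1(C)C)C(=O)OC | intermediate (not isolated)
8 | methyl (1S,2R)-2-formyl-3,3-dimethylcyclobutane-1-carboxylate (trans) | O=C[C@@H]1[C@H](CC1(C)C)C(=O)OC | intermediate
9 | methyl (1S,2R)-2-ethenyl-3,3-dimethylcyclobutane-1-carboxylate | C=C[C@@H]1[C@H](CC1(C)C)C(=O)OC | intermediate
10 | (1S,2R)-2-ethenyl-N-methoxy-N,3,3-trimethylcyclobutane-1-carboxamide | C=C[C@@H]1[C@H](CC1(C)C)C(=O)N(C)OC | intermediate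
11 | 1,1-dimethoxypropan-2-one | CC(=O)C(OC)OC | starting material
12 | ethyl (2E)-4,4-dimethoxy-3-methylbut-2-enoate | CCOC(=O)/C=C(\C)C(OC)OC | intermediate
13 | (2E)-4,4-dimethoxy-3-methylbut-2-en-1-ol | OC/C=C(\C)C(OC)OC | intermediate
14 | [(2S,3R)-3-(dimethoxymethyl)-3-methyloxiran-2-yl]methanol | OC[C@@H]1O[C@@]1(C)C(OC)OC | intermediate
15 | (2R,3R)-2-ethenyl-4,4-dimethoxy-3-methylbutane-1,3-diol | C=C[C@H](CO)[C@@](C)(O)C(OC)OC | intermediate
16 | (3R,4R)-4-ethenyl-3-methyloxolane-2,3-diol | C=C[C@@H]1COC(O)[C@]1(C)O | intermediate
17 | (2R,3S)-2-ethenyl-3-methylpent-4-ene-1,3-diol | C=C[C@H](CO)[C@@](C)(O)C=C | intermediate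
18 | (4S,5R)-4,5-diethenyl-2,2,4-trimethyl-1,3-dioxane | C=C[C@@H]1COC(C)(C)O[C@@]1(C)C=C | intermediate
19 | 9-{2-[(4S,5R)-4-ethenyl-2,2,4-trimethyl-1,3-dioxan-5-yl]ethyl}-9-borabicyclo[3.3.1]nonane | B1(CC[C@@H]3COC(C)(C)O[C@@]3(C)C=C)C2CCCC1CCC2 | intermediate (not isolated)
20 | 2-[(4S,5R)-4-ethenyl-2,2,4-trimethyl-1,3-dioxan-5-yl]ethan-1-ol | OCC[C@@H]1COC(C)(C)O[C@@]1(C)C=C | intermediate
21 | (4S,5R)-4-ethenyl-5-(2-iodoethyl)-2,2,4-trimethyl-1,3-dioxane | ICC[C@@H]1COC(C)(C)O[C@@]1(C)C=C | intermediate
22 | {2-[(4S,5R)-4-ethenyl-2,2,4-trimethyl-1,3-dioxan-5-yl]ethyl}lithium | [Li]CC[C@@H]1COC(C)(C)O[C@@]1(C)C=C | intermediate (not isolated)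
23 | 1-[(1S,2R)-2-ethenyl-3,3-dimethylcyclobutyl]-3-[(4S,5R)-4-ethenyl-2,2,4-trimethyl-1,3-dioxan-5-yl]propan-1-one | C=C[C@@H]1[C@H](CC1(C)C)C(=O)CC[C@@H]1COC(C)(C)O[C@@]1(C)C=C | intermediate
24 | (1R,2Z,4S,5R,9S)-4-hydroxy-5-(hydroxymethyl)-4,11,11-trimethylbicyclo[7.2.0]undec-2-en-8-one isopropylidene acetal | O=C1CC[C@@H]2COC(C)(C)O[C@@]2(C)/C=C\[C@@H]2[C@@H]1CC2(C)C | intermediate
25 | (1R,4S,5R,9S)-4-hydroxy-5-(hydroxymethyl)-4,11,11-trimethylbicyclo[7.2.0]undecan-8-one isopropylidene acetal | O=C1CC[C@@H]2COC(C)(C)O[C@@]2(C)CC[C@@H]2[C@@H]1CC2(C)C | intermediate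
26 | (1R,4S,5R,9S)-4-hydroxy-5-(hydroxymethyl)-4,11,11-trimethyl-8-methylidenebicyclo[7.2.0]undecane isopropylidene acetal | C=C1CC[C@@H]2COC(C)(C)O[C@@]2(C)CC[C@@H]2[C@@H]1CC2(C)C | intermediate
27 | (1R,4S,5R,9S)-5-(hydroxymethyl)-4,11,11-trimethyl-8-methylidenebicyclo[7.2.0]undecan-4-ol | C=C1CC[C@H](CO)[C@@](C)(O)CC[C@@H]2[C@@H]1CC2(C)C | intermediate
28 | (1R,4S,5S,9S)-4-hydroxy-4,11,11-trimethyl-8-methylidenebicyclo[7.2.0]undecane-5-carbaldehyde | C=C1CC[C@H](C=O)[C@@](C)(O)CC[C@@H]2[C@@H]1CC2(C)C | intermediate
29 | phlorisobutyrophenone | CC(C)C(=O)c1c(O)cc(O)cc1O | starting material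
30 | 3,5-dihydroxy-6,6-dimethyl-2-(2-methylpropanoyl)cyclohexa-2,4-dien-1-one | CC(C)C(=O)C1=C(O)C=C(O)C(C)(C)C1=O | intermediate
31 | Knoevenagel alkylidene of 28 and 30 (C1'=C2') | C=C1CC[C@H](C=C2C(=O)C(C)(C)C(=O)C(C(=O)C(C)C)=C2O)[C@@](C)(O)CC[C@@H]3[C@@H]1CC3(C)C | intermediate (not isolated)
32 | 3,5-dihydroxy-4-{[(1R,4S,5R,9S)-4-hydroxy-4,11,11-trimethyl-8-methylidenebicyclo[7.2.0]undecan-5-yl]methyl}-6,6-dimethyl-2-(2-methylpropanoyl)cyclohexa-2,4-dien-1-one | C=C1CC[C@H](CC2=C(O)C(C)(C)C(=O)C(C(=O)C(C)C)=C2O)[C@@](C)(O)CC[C@@H]3[C@@H]1CC3(C)C | intermediate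
33 | CNP0497637.1, (1R,4S,5R,9S) | C=C1CC[C@@H]2CC3=C(O[C@@]2(C)CC[C@@H]2[C@@H]1CC2(C)C)C(C)(C)C(=O)C(C(=O)C(C)C)=C3O | target

## Step count and least certain steps

Total: 24 steps. Longest linear sequence: 17 steps (steps 7–21, 23 and 24). Fragment 1 takes steps 1–6, fragment 2 steps 7–15, and the trione step 22.

**Step 17 (key step).** Intermolecular metathesis may outrun closure. The vinyl group on the quaternary, oxygen-bearing C4 engages slowly, and the nine-membered ring carries transannular strain, so the C2 alkylidene may find another molecule first or the catalyst may decay to hydrides that migrate the alkenes. Fallback (relay metathesis, which delivers the ruthenium to C2 intramolecularly): set out from 8 and use the ylide of (hex-5-en-1-yl)triphenylphosphonium bromide in place of the methylene ylide to give methyl (1S,2R)-2-[(1Z)-hepta-1,6-dien-1-yl]-3,3-dimethylcyclobutane-1-carboxylate F1. Convert it with MeNH(OMe)·HCl and i-PrMgCl into the Weinreb amide F2 and acylate 22 with it to give the relay ketone F3. With the same catalyst the terminal alkene of the tether is loaded first, cyclopentene is expelled, and the resulting C2 alkylidene closes on the C4 vinyl group. The route is rejoined at 24.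

**Step 1.** Facial discrimination by the silyloxy group may be incomplete, and the head-to-head orientation may take a share of the material. Any syn adduct that is not separated becomes the enantiomer of 4 after step 2. Fallback (classical resolution instead of substrate control): set out from 9, saponify with LiOH in THF/H2O to (1S,2R)-2-ethenyl-3,3-dimethylcyclobutane-1-carboxylic acid F4, and crystallise its 1-phenylethylammonium salt F5 (from whichever enantiomer of the amine gives the less soluble salt with the wanted acid) to full enantiopurity. Liberate the acid and couple it with MeNH(OMe)·HCl through its acyl imidazolide. The route is rejoined at 10.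

**Step 14.** Hydroboration may not discriminate well enough between the two vinyl groups, giving attack at the C4 vinyl group or double hydroboration; the steric and inductive bias is real but both are monosubstituted terminal alkenes. Fallback (hydrate the C5 vinyl group before the second one exists): set out from 15 and hydroborate its only alkene (9-BBN; NaOH, H2O2) to (2R,3R)-2-(2-hydroxyethyl)-4,4-dimethoxy-3-methylbutane-1,3-diol F6. Hydrolyse the acetal with aqueous HCl to the lactol (3R,4R)-4-(2-hydroxyethyl)-3-methyloxolane-2,3-diol F7, and methylenate with excess Ph3PCH3Br/KOt-Bu to (2R,3S)-2-(2-hydroxyethyl)-3-methylpent-4-ene-1,3-diol F8. Acetonide formation under equilibrating conditions (2-methoxypropene, PPTS) should select the six-membered 1,3-dioxane over seven-membered alternatives. The route is rejoined at 20.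

**Step 23.** The β-hydroxy aldehyde may not survive amine catalysis. Through its enamine it can lose the tertiary hydroxyl, epimerise at C5, or undergo retro-aldol cleavage of C4–C5, which would open ring B and release strain. A second trione may also add to 31 before hydride transfer. Fallback (mask the tertiary hydroxyl before the aldehyde exists): set out from 27, silylate both hydroxyls with Et3SiOTf/2,6-lutidine to the bis(triethylsilyl) ether F9, and oxidise the primary silyl ether directly under Swern conditions ((COCl)2, DMSO, Et3N) to the β-silyloxy aldehyde F10. Carry out the same reductive alkylation with 30 to the silyl-protected trione F11 and remove the silyl group with HF·pyridine. The route is rejoined at 32.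

**Step 24.** Acid may ionise the tertiary C4–O bond instead of activating the C3' carbonyl. The resulting cation would be captured transannularly by the C8 methylidene or would scramble C4. Closure through the C7' oxygen would give the regioisomeric pyran. Fallback (keep C8 as the ketone through the acid step and methylenate last, so that no alkene can take part): set out from 25 and hydrolyse the acetonide (AcOH/THF/H2O) to the keto diol F12. Oxidise with TEMPO/PhI(OAc)2 to the keto aldehyde F13, alkylate 30 reductively to the keto trione F14, and cyclodehydrate with PPTS to the tetracyclic C8 ketone F15. Then methylenate with excess Ph3PCH3Br/KOt-Bu, the first equivalents of which protect ring D as its enolate. The route is rejoined at 33.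

## Further compounds

F1 | step 17 | methyl (1S,2R)-2-[(1Z)-hepta-1,6-dien-1-yl]-3,3-dimethylcyclobutane-1-carboxylate | C=CCCC/C=C\[C@@H]1[C@H](CC1(C)C)C(=O)OC
F2 | step 17 | (1S,2R)-2-[(1Z)-hepta-1,6-dien-1-yl]-N-methoxy-N,3,3-trimethylcyclobutane-1-carboxamide | C=CCCC/C=C\[C@@H]1[C@H](CC1(C)C)C(=O)N(C)OC
F3 | step 17 | 1-{(1S,2R)-2-[(1Z)-hepta-1,6-dien-1-yl]-3,3-dimethylcyclobutyl}-3-[(4S,5R)-4-ethenyl-2,2,4-trimethyl-1,3-dioxan-5-yl]propan-1-one | C=CCCC/C=C\[C@@H]1[C@H](CC1(C)C)C(=O)CC[C@@H]1COC(C)(C)O[C@@]1(C)C=C
F4 | step 1 | (1S,2R)-2-ethenyl-3,3-dimethylcyclobutane-1-carboxylic acid | C=C[C@@H]1[C@H](CC1(C)C)C(=O)O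
F5 | step 1 | 1-phenylethylammonium (1S,2R)-2-ethenyl-3,3-dimethylcyclobutane-1-carboxylate (hand of the amine not drawn) | C=C[C@@H]1[C@H](CC1(C)C)C(=O)[O-].CC([NH3+])c1ccccc1
F6 | step 14 | (2R,3R)-2-(2-hydroxyethyl)-4,4-dimethoxy-3-methylbutane-1,3-diol | OCC[C@H](CO)[C@@](C)(O)C(OC)OC
F7 | step 14 | (3R,4R)-4-(2-hydroxyethyl)-3-methyloxolane-2,3-diol | OCC[C@@H]1COC(O)[C@]1(C)O
F8 | step 14 | (2R,3S)-2-(2-hydroxyethyl)-3-methylpent-4-ene-1,3-diol | OCC[C@H](CO)[C@@](C)(O)C=C
F9 | step 23 | bis(triethylsilyl) ether of 27 | C=C1CC[C@H](CO[Si](CC)(CC)CC)[C@@](C)(O[Si](CC)(CC)CC)CC[C@@H]2[C@@H]1CC2(C)C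
F10 | step 23 | 4-O-triethylsilyl ether of 28 | C=C1CC[C@H](C=O)[C@@](C)(O[Si](CC)(CC)CC)CC[C@@H]2[C@@H]1CC2(C)C
F11 | step 23 | 4-O-triethylsilyl ether of 32 | C=C1CC[C@H](CC2=C(O)C(C)(C)C(=O)C(C(=O)C(C)C)=C2O)[C@@](C)(O[Si](CC)(CC)CC)CC[C@@H]3[C@@H]1CC3(C)C
F12 | step 24 | (1R,4S,5R,9S)-4-hydroxy-5-(hydroxymethyl)-4,11,11-trimethylbicyclo[7.2.0]undecan-8-one | O=C1CC[C@H](CO)[C@@](C)(O)CC[C@@H]2[C@@H]1CC2(C)C
F13 | step 24 | (1R,4S,5S,9S)-4-hydroxy-4,11,11-trimethyl-8-oxobicyclo[7.2.0]undecane-5-carbaldehyde | O=C1CC[C@H](C=O)[C@@](C)(O)CC[C@@H]2[C@@H]1CC2(C)C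
F14 | step 24 | 8-oxo analogue of 32 (C8 ketone in place of the methylidene) | O=C1CC[C@H](CC2=C(O)C(C)(C)C(=O)C(C(=O)C(C)C)=C2O)[C@@](C)(O)CC[C@@H]3[C@@H]1CC3(C)C
F15 | step 24 | 8-oxo analogue of 33 (C8 ketone in place of the methylidene) | O=C1CC[C@@H]2CC3=C(O[C@@]2(C)CC[C@@H]2[C@@H]1CC2(C)C)C(C)(C)C(=O)C(C(=O)C(C)C)=C3O
A1 | alternative 1 | tetracyclic 2H-pyran with C8 ketone and C5=C1' double bond | O=C1CCC2=CC3=C(O[C@@]2(C)CC[C@@H]2[C@@H]1CC2(C)C)C(C)(C)C(=O)C(C(=O)C(C)C)=C3O
A2 | alternative 1 | (1R,4E,9S)-4,11,11-trimethyl-8-oxobicyclo[7.2.0]undec-4-ene-5-carbaldehyde | O=C1CC/C(C=O)=C(/C)CC[C@@H]2[C@@H]1CC2(C)C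
A3 | alternative 2 | trans-bicyclo[7.2.0]undecan-8-one acetonide, identical with 25 | O=C1CC[C@@H]2COC(C)(C)O[C@@]2(C)CC[C@@H]2[C@@H]1CC2(C)C
A4 | alternative 2 | (2Z,6S,7R)-6-hydroxy-7-(hydroxymethyl)-6-methylcyclonon-2-en-1-one isopropylidene acetal | O=C1CC[C@@H]2COC(C)(C)O[C@@]2(C)CC/C=C\1
A5 | alternative 3 | methyl (1R,4S,5S,9S)-4-hydroxy-4,11,11-trimethyl-8-methylidenebicyclo[7.2.0]undecane-5-carboxylate | C=C1CC[C@H](C(=O)OC)[C@@](C)(O)CC[C@@H]2[C@@H]1CC2(C)C
A6 | alternative 3 | methyl 2-bromo-5-[(1S,2R)-3,3-dimethyl-2-(3-oxobutyl)cyclobutyl]hex-5-enoate | C=C(CCC(Br)C(=O)OC)[C@H]1CC(C)(C)[C@@H]1CCC(C)=O
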